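Before spending a small charge of starting material, read what the autumn run already holds: its target stalls near 27.8 % at 1.33 min, below the 50.0 % its partner charge allows, with starting material down to 0.5 %.

the same everywhere: starting material 1.3 M

| run | partner | remark | time |
|---|---|---|---|
| autumn | 0.65 M | run made earlier |  |
| flask | 1.30 M |  | 10 min |

autumn run (percent of the starting material charged)

| time / min | target / % | starting material / % |
|---|---|---|
| 0.667 | 24.1 | 5.9 |
| 1.33 | 27.8 | 0.5 |
| 2.00 | 26.9 | 0 |
| 2.50 | 26.1 | 0 |
| 3.00 | 24.9 | 0 |

(scatter of a reading: 0.3 percentage points)



1. when, up to 10 min, the flask holds most target
2. the amount of target, in percent of the starting material charged, at that time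
3. earliest time at which at least nineteen twentieths of that best amount are there, in min
4. latest time at which they still are, in min

So, if one partner goes into each target and nothing else takes partner, the autumn run's 0.361 M of target leaves 0.289 M of partner at the stall. Treat that stall as a balance, then, and let c(rest) be the charge not turned into target, which gives 1.33 M⁻¹ as a reading: this is the binding quotient Q, an apparent equilibrium constant, c(target) divided by c(partner) times c(rest). Hold Q and raise partner to 1.30 M, and the quadratic for this flask gives 0.619 M of target, or 47.6 % of the starting material, which is my own reckoning. But autumn target sinks to 24.9 % by 3.00 min, so I take that figure as the high side.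

The forecast stands lower than my figure, at 45 % near 1.2 min, with the window from 0.75 min to 1.95 min, and it adds the caution "Decay might speed up with partner".

The flask gives 42.8 % at 1.08 min, with the window from 0.748 min to 1.63 min, which closes earlier than forecast. At that best time this flask holds 8.75 % as over-reaction product and 47.3 % as intermediate.

    partner + intermediate ⇌ target (K = 2.07 M⁻¹, k = 2.31 M⁻¹ min⁻¹)
    partner + target → over-reaction product (k = 0.391 M⁻¹ min⁻¹)
    starting material → intermediate (k = 4.16 min⁻¹)

This flask delivered 89.9 % of what Q reckoned. Now take a neighbour flask, the same but charged with 0.52 M of starting material: there Q gives 0.298 M of target, or 57.2 % of its charge, the same share brings that to 51.4 %, and the neighbour's best stands at 49.6 %.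

The earlier runs and the new flask are simulated for substances that don't exist, noise included.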